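**Retrosynthetic overview**
1. Feature: the only ring, a furan-2(5H)-one, carries the contiguous array O1–C5(H)(chain)–C4(CO2H)=C3(CH3)–C2(=O). This is the connectivity of a 2-methyl-2,3-allenoic acid whose own carboxyl oxygen has bonded to the γ-carbon and whose central carbon has picked up a one-carbon acyl unit.
2. The free acid comes from its benzyl ester. In the ester, O1–C5 and C4–C(=O) are cut together, giving the (aR)-allenoic acid, CO and benzyl alcohol. This cascade closes the only ring and converts the axis into the C5 centre.
3. The C2–C3 bond (carboxyl carbon to methyl-bearing carbon) is cut by retro-hydroxycarbonylation, anti SN2′, to the (S)-propargylic mesylate.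
4. The (S)-carbinol comes from asymmetric transfer hydrogenation of an ynone. The ynone is built from 1-propynylmagnesium bromide and the C14 acetoxy aldehyde derived from 1,14-tetradecanediol.

Key step: step 8

Remark: ring atoms are numbered as in furan-2(5H)-one (O1, C2 carbonyl, C3 methyl-bearing, C4 carboxyl-bearing, C5 stereocentre), so C5 is locant 2 in the systematic 2,5-dihydrofuran names; neutral ligands on palladium are left out of the SMILES of 10, 11, 14 and 15.
Remark: the carbinol centre is set by reduction of an ynone and not by direct catalytic alkynylation, because unbranched enolisable aldehydes are weak substrates for zinc-based alkynylation; two routine extra steps keep the risk in step 8.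

Step 1
Reactants: 1 1,14-tetradecanediol
Product: 2 14-hydroxytetradecyl acetate
Conditions: Ac2O (0.6 equiv), Et3N, DMAP (5 mol %), THF, rt; chromatography, recovered 1 recycled
Reagents that add atoms: acetic anhydride, CC(=O)OC(C)=O
Why: DMAP-catalysed acylation of a symmetrical diol with the anhydride as limiting reagent should give a statistical mixture from which the monoacetate is easily separated by polarity.

Step 2
Reactants: 2 14-hydroxytetradecyl acetate
Product: 3 14-oxotetradecyl acetate
Conditions: TEMPO (10 mol %), PhI(OAc)2 (1.1 equiv), CH2Cl2, rt
Reagents that add atoms: none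
Why: Oxoammonium-mediated (TEMPO/PhI(OAc)2) oxidation of a primary alcohol stops at the aldehyde in the absence of water and does not touch the acetate.

Step 3
Reactants: 3 14-oxotetradecyl acetate; 4 1-propynylmagnesium bromide
Product: 5 (±)-14-hydroxyheptadec-15-yn-1-yl acetate
Conditions: 4 (0.5 M in THF, 1.1 equiv), THF, −78 to −20 °C; sat. aq NH4Cl
Reagents that add atoms: 1-propynylmagnesium bromide, CC#C[Mg]Br
Why: Grignard 1,2-addition of an alkynyl nucleophile is far faster at the aldehyde than at the acetate at low temperature, and the carbinol centre may form racemic because step 4 erases it.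

Step 4
Reactants: 5 (±)-14-hydroxyheptadec-15-yn-1-yl acetate
Product: 6 14-oxoheptadec-15-yn-1-yl acetate
Conditions: Dess–Martin periodinane (1.2 equiv), CH2Cl2, 0 °C to rt
Reagents that add atoms: none
Why: Dess–Martin oxidation converts a secondary propargylic alcohol into the conjugated ynone under mild, non-basic conditions that spare the alkyne and the acetate.

Step 5
Reactants: 6 14-oxoheptadec-15-yn-1-yl acetate
Product: 7 (14S)-14-hydroxyheptadec-15-yn-1-yl acetate
Conditions: Ru[(S,S)-TsDPEN](p-cymene) (1 mol %), i-PrOH (0.1 M), rt
Reagents that add atoms: none
Why: In the Noyori asymmetric transfer hydrogenation of alkynyl ketones the base-free (S,S)-ruthenium amido complex delivers hydride and proton through an outer-sphere six-membered transition state in which the alkynyl π system takes the place usually held by an aryl group, which should set C14 as S in high enantiomeric purity and leave the triple bond and the acetate intact.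

Step 6
Reactants: 7 (14S)-14-hydroxyheptadec-15-yn-1-yl acetate
Product: 8 (14S)-14-(methylsulfonyloxy)heptadec-15-yn-1-yl acetate
Conditions: MsCl (1.3 equiv), Et3N (1.5 equiv), CH2Cl2, −78 to −20 °C; cold aqueous work-up, used crude
Reagents that add atoms: methanesulfonyl chloride, CS(=O)(=O)Cl
Why: O-sulfonylation leaves the C14–O bond untouched, so the S configuration is retained, and the solvolytically labile propargylic mesylate is carried on without chromatography.

Step 7
Reactants: 8 (14S)-14-(methylsulfonyloxy)heptadec-15-yn-1-yl acetate; 9 carbon monoxide
Product: 12 (aR)-17-acetoxy-2-methylheptadeca-2,3-dienoic acid, via allenylpalladium mesylate 10 (not isolated), via dienoylpalladium mesylate 11 (not isolated)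
Conditions: Pd(PPh3)4 (3 mol %), CO (1 atm), THF–H2O (10:1), rt, short reaction time; chromatography to remove phosphine
Reagents that add atoms: carbon monoxide, [C-]#[O+]; water, O
Why: In this palladium-catalysed hydroxycarbonylation of an enantioenriched secondary propargylic mesylate, zerovalent palladium displaces mesylate anti in the SN2′ sense at the methyl-bearing alkyne carbon to give 10, CO inserts with retention to give 11 and water cleaves the acyl–metal bond, so the (S) centre is translated into the (aR) axis.

Step 8
Reactants: 12 (aR)-17-acetoxy-2-methylheptadeca-2,3-dienoic acid; 9 carbon monoxide; 13 benzyl alcohol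
Product: 16 benzyl (2R)-2-(13-acetoxytridecyl)-4-methyl-5-oxo-2,5-dihydrofuran-3-carboxylate, via butenolid-4-ylpalladium chloride 14 (not isolated), via butenolide-4-carbonylpalladium chloride 15 (not isolated)
Conditions: PdCl2(MeCN)2 (5 mol %), p-benzoquinone (1.5 equiv), BnOH (5 equiv), CO (1 atm, raised to 5 bar if needed), 4 Å MS, THF, 0 °C to rt, 12 added slowly
Reagents that add atoms: carbon monoxide, [C-]#[O+]; benzyl alcohol, OCc1ccccc1
Why: Proposed new method: divalent palladium coordinates the distal allene π bond of 12 (future C4–C5), which lies in the plane of the carboxyl group, on the side remote from that group; the carboxyl oxygen then adds anti to the metal at the γ-carbon to form O1–C5 and the σ-vinyl complex 14 with palladium on the former central carbon C4, CO inserts to give acyl complex 15, benzyl alcohol cleaves it to 16 (C4–C(=O) made), and p-benzoquinone together with the two protons released returns zerovalent palladium to the divalent state. The closest known reaction types are the oxypalladation–alkoxycarbonylation of allenes carrying hydroxyl or protected amine nucleophiles, in which a vinylpalladium on the central carbon is trapped by CO and an alcohol, and the PdCl2-catalysed cyclisation–coupling of 2,3-allenoic acids through the same butenolid-4-ylpalladium species, so only the union of the two is untested. The furan-2(5H)-one ring closes in the 5-endo-trig mode, which is geometrically easy here because the p orbital attacked at C5 points directly at the carboxyl oxygen. C5 is the only new stereocentre and is controlled by the allene axis: the tethered oxygen can reach C5 only from its own side, within the plane that separates H from the chain, so the (aR) axis maps onto 5R (2R in the systematic name), as in the halolactonisation of enantioenriched 2,3-allenoic acids. The step needs attack at the γ-carbon and not at the central carbon, which the tether secures because the alternative is a strained four-membered lactone, and it needs CO capture to outrun protonolysis, homocoupling and loss of axial purity, which excess CO, a low stationary concentration of 12 and a nearly neutral, halide-poor medium should secure. For this reason p-benzoquinone is used instead of the customary CuCl2, which on its own turns 2,3-allenoic acids into 4-chlorobutenolides, liberates HCl that favours protonolysis and supplies the chloride that racemises allenes by reversible halopalladation.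

Step 9
Reactants: 16 benzyl (2R)-2-(13-acetoxytridecyl)-4-methyl-5-oxo-2,5-dihydrofuran-3-carboxylate
Product: 17 (2R)-2-(13-acetoxytridecyl)-4-methyl-5-oxo-2,5-dihydrofuran-3-carboxylic acid
Conditions: H2 (1 atm), 10% Pd/C, EtOAc, rt, stopped after uptake of one equivalent
Reagents that add atoms: none
Why: Heterogeneous hydrogenolysis of the benzylic C–O bond is much faster than saturation of the tetrasubstituted, doubly acyl-substituted C3=C4 alkene or cleavage of the C5–O1 bond, so a brief neutral reaction should free the acid with C5 and the acetate unchanged.

**Compound list**
1 | 1,14-tetradecanediol | OCCCCCCCCCCCCCCO | starting material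
2 | 14-hydroxytetradecyl acetate | CC(=O)OCCCCCCCCCCCCCCO | intermediate
3 | 14-oxotetradecyl acetate | CC(=O)OCCCCCCCCCCCCCC=O | intermediate
4 | 1-propynylmagnesium bromide | CC#C[Mg]Br | starting material
5 | (±)-14-hydroxyheptadec-15-yn-1-yl acetate | CC#CC(O)CCCCCCCCCCCCCOC(C)=O | intermediate
6 | 14-oxoheptadec-15-yn-1-yl acetate | CC#CC(=O)CCCCCCCCCCCCCOC(C)=O | intermediate
7 | (14S)-14-hydroxyheptadec-15-yn-1-yl acetate | CC#C[C@@H](O)CCCCCCCCCCCCCOC(C)=O | intermediate
8 | (14S)-14-(methylsulfonyloxy)heptadec-15-yn-1-yl acetate | CC#C[C@@H](OS(C)(=O)=O)CCCCCCCCCCCCCOC(C)=O | intermediate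
9 | carbon monoxide | [C-]#[O+] | starting material
10 | (aR)-(17-acetoxyheptadeca-2,3-dien-2-yl)palladium methanesulfonate (PPh3 ligands omitted, not isolated) | CC([Pd]OS(C)(=O)=O)=[C@@]=C([H])CCCCCCCCCCCCCOC(C)=O | intermediate
11 | (aR)-(17-acetoxy-2-methylheptadeca-2,3-dienoyl)palladium methanesulfonate (PPh3 ligands omitted, not isolated) | CC(C(=O)[Pd]OS(C)(=O)=O)=[C@@]=C([H])CCCCCCCCCCCCCOC(C)=O | intermediate
12 | (aR)-17-acetoxy-2-methylheptadeca-2,3-dienoic acid | OC(=O)C(C)=[C@]=C([H])CCCCCCCCCCCCCOC(C)=O | intermediate
13 | benzyl alcohol | OCc1ccccc1 | starting material
14 | [(2R)-2-(13-acetoxytridecyl)-4-methyl-5-oxo-2,5-dihydrofuran-3-yl]palladium chloride (neutral ligands omitted, not isolated) | CC(=O)OCCCCCCCCCCCCC[C@H]1OC(=O)C(C)=C1[Pd]Cl | intermediate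
15 | [(2R)-2-(13-acetoxytridecyl)-4-methyl-5-oxo-2,5-dihydrofuran-3-carbonyl]palladium chloride (neutral ligands omitted, not isolated) | CC(=O)OCCCCCCCCCCCCC[C@H]1OC(=O)C(C)=C1C(=O)[Pd]Cl | intermediate
16 | benzyl (2R)-2-(13-acetoxytridecyl)-4-methyl-5-oxo-2,5-dihydrofuran-3-carboxylate | CC(=O)OCCCCCCCCCCCCC[C@H]1OC(=O)C(C)=C1C(=O)OCc1ccccc1 | intermediate
17 | (2R)-2-(13-acetoxytridecyl)-4-methyl-5-oxo-2,5-dihydrofuran-3-carboxylic acid | CC(=O)OCCCCCCCCCCCCC[C@H]1OC(=O)C(C)=C1C(=O)O | target

Total step count: 9
Longest linear sequence: 9 steps (1 to 17)

**Steps most likely to fail**

Step 8. The C4–palladium bond may be protonated before CO inserts, which amounts to plain cycloisomerisation. Two vinylpalladium units may couple oxidatively. The axis may lose purity by reversible chloropalladation, or CO may reduce the catalyst to palladium black faster than the quinone reoxidises it. The fallback uses known chemistry only, sets out from 12 and comes back at 16. Iodolactonisation of 12 with I2 and NaHCO3 in MeCN at 0 °C follows the same axis-to-centre course and is established for enantioenriched 2,3-allenoic acids. It should give 13-[(2R)-3-iodo-4-methyl-5-oxo-2,5-dihydrofuran-2-yl]tridecyl acetate F1. Heck-type alkoxycarbonylation of this vinyl iodide with PdCl2(PPh3)2, CO (1 atm) and benzyl alcohol 13 in DMF at 50 °C should then deliver 16. The weak base 2,6-lutidine is chosen to spare the acidic C5–H.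

Step 7. The allenylpalladium species 10 may lose configurational integrity through bimolecular exchange with zerovalent palladium before CO inserts. The mesylate may also solvolyse, and the acid may begin to cyclise prematurely. In the fallback, optical purity is drawn from classical resolution instead of chirality transfer. It sets out from 12 of eroded enantiomeric purity and comes back at 12. The acid is crystallised as its salt with a 1-phenylethylamine antipode, a resolution known for 2,3-allenoic acids. Which antipode gives the less soluble salt must be found by trial, and that one is used to furnish 1-phenylethylammonium (aR)-17-acetoxy-2-methylheptadeca-2,3-dienoate F2. Partition between cold dilute HCl and Et2O returns enriched 12.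

Step 9. Saturation of the C3=C4 alkene or hydrogenolytic opening of the allylic C5–O1 bond may compete with debenzylation. The fallback removes the reductive step altogether, sets out from 12 and comes back at 17. The acylpalladium species is intercepted with 4-methoxybenzyl alcohol in place of 13, either under the conditions of step 8 or through the carbonylation of F1. This should give 4-methoxybenzyl (2R)-2-(13-acetoxytridecyl)-4-methyl-5-oxo-2,5-dihydrofuran-3-carboxylate F3. Acidolysis of F3 with CF3CO2H and anisole in CH2Cl2 at 0 °C should release 17 without touching the alkene, lactone or acetate.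

**Further compounds**
F1 | step 8 | 13-[(2R)-3-iodo-4-methyl-5-oxo-2,5-dihydrofuran-2-yl]tridecyl acetate | CC(=O)OCCCCCCCCCCCCC[C@H]1OC(=O)C(C)=C1I
F2 | step 7 | 1-phenylethylammonium (aR)-17-acetoxy-2-methylheptadeca-2,3-dienoate (one amine enantiomer, whose configuration the SMILES omits) | CC([NH3+])c1ccccc1.[O-]C(=O)C(C)=[C@]=C([H])CCCCCCCCCCCCCOC(C)=O
F3 | step 9 | 4-methoxybenzyl (2R)-2-(13-acetoxytridecyl)-4-methyl-5-oxo-2,5-dihydrofuran-3-carboxylate | CC(=O)OCCCCCCCCCCCCC[C@H]1OC(=O)C(C)=C1C(=O)OCc1ccc(OC)cc1
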